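**Retrosynthetic overview**

1. Target ⇐ acetylation and B-alkyl Suzuki–Miyaura coupling (C12–C13) of a C9-vinyl decalin with methyl (Z)-4-hydroxy-3-iodobut-2-enoate, which fixes the side-chain E-alkene; the vinyl group comes from a C11 aldehyde.
2. The C6=C7 alkene ⇐ a C6–OH/C7–NO2 pair, removed through the nitroalkene, its thiol adduct and a tin hydride elimination.
3. Key disconnection, ring B at C8–C9 and C6–C7: a ring-A 1,5-dialdehyde (C6–C5–C10–C9–C11) plus methyl (E)-3-nitroacrylate (C7–C8–C17), joined by an amine-catalysed Michael/Henry domino.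
4. Enabling feature: the C17 ester on C8 and carbon C11 on C9 stand 1,4, so C8 and C9 are both α-carbons of like polarity, and C7 is an unsubstituted alkene CH between C8 and C6; a nitro group on C7 can therefore reverse the polarity of C8, close C6–C7 as a nucleophile and leave again.
5. Ring order: ring A is bought (2,2,6-trimethylcyclohexanone); C10 is set by asymmetric α-vinylation, C5 through a temporary borinane ring; ring B is formed in the key step.

Key step: step 7

Remarks: positions are given in labdane numbering (ring A = C1–C5, C10; ring B = C5–C10; C17 = ester carbon on C8; C11–C16 = side chain). Methyl glyoxylate is used as its commercial toluene solution. For step 1 the sense of induction on this ketone is not known, so the ligand enantiomer that gives the (S)-vinyl ketone is to be used (written below as the (R)-ligand).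

**Step 1**
Reactants: 1 2,2,6-trimethylcyclohexan-1-one (racemic); 2 vinyl bromide
Product: 3 (2S)-2-ethenyl-2,6,6-trimethylcyclohexan-1-one
Conditions: Pd2(dba)3 (2 mol%), (R)-2-(dicyclohexylphosphino)-2'-(dimethylamino)-1,1'-binaphthyl (5 mol%), NaOtBu, 2 (1 M in THF), toluene, 23 → 50 °C
Reagents that add atoms: none
Why: Palladium-catalysed asymmetric α-vinylation of a ketone enolate: 1 can enolise only towards C-10, and reductive elimination from the vinylpalladium enolate carrying the bulky chiral monophosphine should create the quaternary C-10 centre with the configuration chosen by the ligand.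

**Step 2**
Reactants: 3 (2S)-2-ethenyl-2,6,6-trimethylcyclohexan-1-one
Product: 4 (1S)-1-ethenyl-1,3,3-trimethyl-2-methylidenecyclohexane
Conditions: Ph3PCH3Br, KOtBu, toluene, 110 °C
Reagents that add atoms: methyltriphenylphosphonium bromide, C[P+](c1ccccc1)(c1ccccc1)c1ccccc1.[Br-]
Why: Wittig methylenation under forcing conditions of the kind that convert ketones flanked by two quaternary carbons; no stereocentre is formed and C-10 cannot epimerise because 3 has no α-hydrogen.

**Step 3**
Reactants: 4 (1S)-1-ethenyl-1,3,3-trimethyl-2-methylidenecyclohexane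
Product: 6 2-[(1S,2R)-2-(hydroxymethyl)-1,3,3-trimethylcyclohexyl]ethan-1-ol, via trans-fused B-thexylborinane 5 (not isolated)
Conditions: thexylborane (from BH3·THF and 2,3-dimethylbut-2-ene), THF, −20 → 23 °C, high dilution; then NaOH, H2O2, 0 → 23 °C
Reagents that add atoms: hydrogen peroxide, OO
Why: Cyclic hydroboration of a 1,4-diene with a monoalkylborane, then oxidation: the vinyl group reacts first (boron on C-11), and the tethered B–H then adds to the exocyclic methylene with boron on C-6 and hydrogen on C-5 from the face of the C-9 arm, the other face being blocked by the axial methyl groups on C-4 and C-10, so the trans-fused borinane and, after oxidation with retention, the 5,10-trans diol should result.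

**Step 4**
Reactants: 6 2-[(1S,2R)-2-(hydroxymethyl)-1,3,3-trimethylcyclohexyl]ethan-1-ol
Product: 7 (1R,2S)-2,6,6-trimethyl-2-(2-oxoethyl)cyclohexane-1-carbaldehyde
Conditions: (COCl)2, DMSO, CH2Cl2, −78 °C; then i-Pr2NEt, −78 → 0 °C
Reagents that add atoms: none
Why: Swern oxidation: both hydroxyls are activated at −78 °C before the base is added, which avoids lactol and lactone formation, and the cold, weakly basic conditions should leave the aldehyde α-centre C-5 untouched.

**Step 5**
Reactants: 8 methyl glyoxylate; 9 nitromethane
Product: 10 methyl 2-hydroxy-3-nitropropanoate (racemic)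
Conditions: Et3N (5 mol%), 9 (excess), THF, 0 → 23 °C
Reagents that add atoms: none
Why: Henry (nitroaldol) addition of nitromethane to the highly electrophilic glyoxylate aldehyde; the new carbinol centre is racemic and is destroyed in step 6.

**Step 6**
Reactants: 10 methyl 2-hydroxy-3-nitropropanoate
Product: 12 methyl (2E)-3-nitroprop-2-enoate, via mesylate 11 (not isolated)
Conditions: MeSO2Cl, Et3N, CH2Cl2, −20 °C
Reagents that add atoms: none
Why: Mesylation followed by E1cB elimination through the nitronate, the standard dehydration of β-nitro alcohols, which should give the conjugated (E)-nitroalkene.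

**Step 7**
Reactants: 7 (1R,2S)-2,6,6-trimethyl-2-(2-oxoethyl)cyclohexane-1-carbaldehyde; 12 methyl (2E)-3-nitroprop-2-enoate
Product: 14 methyl (1R,2R,3S,4S,4aR,8aR)-1-formyl-4-hydroxy-5,5,8a-trimethyl-3-nitrodecahydronaphthalene-2-carboxylate, via open-chain Michael adduct 13 (not isolated)
Conditions: 12 (1.2 equiv), (S)-2-[diphenyl(trimethylsilyloxy)methyl]pyrrolidine (20 mol%), PhCO2H (20 mol%), CH2Cl2, 0 → 23 °C; then Et3N (1 equiv), 23 °C
Reagents that add atoms: none
Why: Mechanism: the secondary amine condenses only with the unhindered CH2–CHO arm (C-11) of 7 to give the (E)-enamine, whose β-carbon C-9 adds to the ester-bearing carbon of 12 (C-8, made the electrophilic position by the nitro group on C-7) to give 13 after hydrolysis; triethylamine then forms the C-7 nitronate, which adds to the C-6 aldehyde and closes ring B. The closest known reaction types are the amine-catalysed Michael/Henry domino of pentane-1,5-dials with nitroalkenes to give nitrocyclohexanols and the diarylprolinol silyl ether-catalysed Michael addition of aldehydes to β-nitroacrylates. Ring B is closed by a 6-exo-trig nitro-aldol addition of C-7 to the C-6 carbonyl. C-8 is set by the catalyst (attack on the enamine face away from the diarylsilyloxymethyl group, synclinal approach with the nitro group over the enamine nitrogen; the (S)-catalyst is the enantiomer predicted to give the target configuration), C-9 is formed epimeric but is α to the aldehyde and should equilibrate under the amines to the equatorial position, and C-6 and C-7 should settle equatorial through the reversible Henry step and are removed in steps 8 and 9. The step needs chemoselectivity between the two aldehydes, secured by the neopentylic, α-branched C-6 aldehyde not forming an enamine; regioselectivity in the addition to 12, secured by nitro being the stronger acceptor; and catalyst control over the facial bias that C-10 exerts on the enamine, which is the one selectivity the substrate does not secure.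

**Step 8**
Reactants: 14 methyl (1R,2R,3S,4S,4aR,8aR)-1-formyl-4-hydroxy-5,5,8a-trimethyl-3-nitrodecahydronaphthalene-2-carboxylate
Product: 17 methyl 1-formyl-5,5,8a-trimethyl-3-nitro-4-(phenylsulfanyl)decahydronaphthalene-2-carboxylate (epimer mixture at C-6 and C-7, other centres as in 14), via C-6 mesylate 15 (not isolated), via nitroalkene 16 (not isolated)
Conditions: MeSO2Cl, Et3N, CH2Cl2, −20 °C; then PhSH, 0 °C
Reagents that add atoms: thiophenol, Sc1ccccc1
Why: Mesylation and E1cB elimination of the β-nitro alcohol (the C-7 hydrogen α to nitro is the most acidic one) followed by conjugate addition of the thiol to C-6 of the nitroalkene in the same flask, a standard entry to β-nitro sulfides; the two new centres form as a mixture and are removed in step 9.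

**Step 9**
Reactants: 17 β-nitro sulfide (epimer mixture)
Product: 18 methyl (1R,2S,4aR,8aR)-1-formyl-5,5,8a-trimethyl-1,2,4a,5,6,7,8,8a-octahydronaphthalene-2-carboxylate
Conditions: Bu3SnH, AIBN, toluene, 90 °C
Reagents that add atoms: none
Why: Radical elimination of a β-nitro sulfide with tin hydride: the stannyl radical removes the nitro group and the C-7 radical expels the phenylthiyl radical, so the alkene is placed regiospecifically between C-6 and C-7 without base and without touching C-8 or C-9.

**Step 10**
Reactants: 18 methyl (1R,2S,4aR,8aR)-1-formyl-5,5,8a-trimethyl-1,2,4a,5,6,7,8,8a-octahydronaphthalene-2-carboxylate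
Product: 19 methyl (1R,2S,4aR,8aS)-1-ethenyl-5,5,8a-trimethyl-1,2,4a,5,6,7,8,8a-octahydronaphthalene-2-carboxylate
Conditions: Ph3PCH3Br, KN(SiMe3)2, THF, −78 → 0 °C (ylide preformed)
Reagents that add atoms: methyltriphenylphosphonium bromide, C[P+](c1ccccc1)(c1ccccc1)c1ccccc1.[Br-]
Why: Wittig methylenation with the preformed ylide at low temperature: addition to the aldehyde should outrun deprotonation at C-8, and C-9, the only centre at risk, already has its preferred equatorial configuration.

**Step 11**
Reactants: 20 methyl 4-hydroxybut-2-ynoate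
Product: 21 methyl (2Z)-4-hydroxy-3-iodobut-2-enoate
Conditions: NaI, AcOH, 70 °C
Reagents that add atoms: sodium iodide, [Na+].[I-]
Why: Hydroiodination of an ynoate: conjugate addition of iodide and anti protonation should give the (Z)-β-iodo enoate, in which the hydroxymethyl group is trans to the ester and cannot lactonise.

**Step 12**
Reactants: 19 methyl (1R,2S,4aR,8aS)-1-ethenyl-5,5,8a-trimethyl-1,2,4a,5,6,7,8,8a-octahydronaphthalene-2-carboxylate; 21 methyl (2Z)-4-hydroxy-3-iodobut-2-enoate
Product: 23 methyl (1R,2S,4aR,8aS)-1-[(3E)-3-(hydroxymethyl)-5-methoxy-5-oxopent-3-en-1-yl]-5,5,8a-trimethyl-1,2,4a,5,6,7,8,8a-octahydronaphthalene-2-carboxylate, via B-alkyl-9-BBN borane 22 (not isolated)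
Conditions: 9-BBN-H, THF, 0 → 23 °C; then 21, PdCl2(dppf) (5 mol%), AsPh3, K3PO4 (3 M aq.), DMF, 23 °C
Reagents that add atoms: none
Why: Chemoselective hydroboration of the monosubstituted vinyl group with 9-BBN-H (the cis-disubstituted ring alkene reacts far more slowly) followed by B-alkyl Suzuki–Miyaura coupling, which proceeds with retention at the vinyl iodide and so sets the (E)-trisubstituted enoate.

**Step 13**
Reactants: 23 hydroxy diester
Product: 24 methyl (1R,2S,4aR,8aS)-1-[(3E)-3-(acetyloxymethyl)-5-methoxy-5-oxopent-3-en-1-yl]-5,5,8a-trimethyl-1,2,4a,5,6,7,8,8a-octahydronaphthalene-2-carboxylate (CNP0190145.1)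
Conditions: Ac2O, pyridine, DMAP (cat.), CH2Cl2, 0 °C
Reagents that add atoms: acetic anhydride, CC(=O)OC(C)=O
Why: Acetylation of the primary allylic alcohol under nucleophilic catalysis; no stereocentre is affected.

**Compound list**

1 | 2,2,6-trimethylcyclohexan-1-one (racemic) | CC1CCCC(C)(C)C1=O | starting material
2 | vinyl bromide | C=CBr | starting material
3 | (2S)-2-ethenyl-2,6,6-trimethylcyclohexan-1-one | C=C[C@]1(C)CCCC(C)(C)C1=O | intermediate
4 | (1S)-1-ethenyl-1,3,3-trimethyl-2-methylidenecyclohexane | C=C[C@]1(C)CCCC(C)(C)C1=C | intermediate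
5 | trans-fused B-(2,3-dimethylbutan-2-yl)borinane (boron joins C-11 and C-6, H-5 anti to the C-10 methyl) | CC(C)C(C)(C)B1CC[C@]2(C)CCCC(C)(C)[C@H]2C1 | intermediate
6 | 2-[(1S,2R)-2-(hydroxymethyl)-1,3,3-trimethylcyclohexyl]ethan-1-ol | OCC[C@]1(C)CCCC(C)(C)[C@H]1CO | intermediate
7 | (1R,2S)-2,6,6-trimethyl-2-(2-oxoethyl)cyclohexane-1-carbaldehyde | O=CC[C@]1(C)CCCC(C)(C)[C@H]1C=O | intermediate
8 | methyl glyoxylate | COC(=O)C=O | starting material
9 | nitromethane | C[N+](=O)[O-] | starting material
10 | methyl 2-hydroxy-3-nitropropanoate (racemic) | COC(=O)C(O)C[N+](=O)[O-] | intermediate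
11 | methyl 2-(methanesulfonyloxy)-3-nitropropanoate | COC(=O)C(OS(C)(=O)=O)C[N+](=O)[O-] | intermediate
12 | methyl (2E)-3-nitroprop-2-enoate | COC(=O)/C=C/[N+](=O)[O-] | intermediate
13 | methyl 3-[(1S,2R)-2-formyl-1,3,3-trimethylcyclohexyl]-2-(nitromethyl)-4-oxobutanoate (C-8 as in the target, C-9 as formed kinetically) | O=C[C@@H]([C@H](C[N+](=O)[O-])C(=O)OC)[C@]1(C)CCCC(C)(C)[C@H]1C=O | intermediate
14 | methyl (1R,2R,3S,4S,4aR,8aR)-1-formyl-4-hydroxy-5,5,8a-trimethyl-3-nitrodecahydronaphthalene-2-carboxylate (trans-decalin, all four ring-B substituents equatorial) | O=C[C@@H]1[C@@H](C(=O)OC)[C@H]([N+](=O)[O-])[C@@H](O)[C@@H]2C(C)(C)CCC[C@@]12C | intermediate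
15 | methanesulfonate of 14 at the C-6 oxygen | O=C[C@@H]1[C@@H](C(=O)OC)[C@H]([N+](=O)[O-])[C@@H](OS(C)(=O)=O)[C@@H]2C(C)(C)CCC[C@@]12C | intermediate
16 | methyl 1-formyl-5,5,8a-trimethyl-3-nitro-1,2,4a,5,6,7,8,8a-octahydronaphthalene-2-carboxylate (C-6=C-7 nitroalkene, other centres as in 14) | O=C[C@@H]1[C@@H](C(=O)OC)C([N+](=O)[O-])=C[C@@H]2C(C)(C)CCC[C@@]12C | intermediate
17 | methyl 1-formyl-5,5,8a-trimethyl-3-nitro-4-(phenylsulfanyl)decahydronaphthalene-2-carboxylate (epimer mixture at C-6 and C-7, other centres as in 14) | O=C[C@@H]1[C@@H](C(=O)OC)C([N+](=O)[O-])C(Sc3ccccc3)[C@@H]2C(C)(C)CCC[C@@]12C | intermediate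
18 | methyl (1R,2S,4aR,8aR)-1-formyl-5,5,8a-trimethyl-1,2,4a,5,6,7,8,8a-octahydronaphthalene-2-carboxylate | O=C[C@@H]1[C@@H](C(=O)OC)C=C[C@@H]2C(C)(C)CCC[C@@]12C | intermediate
19 | methyl (1R,2S,4aR,8aS)-1-ethenyl-5,5,8a-trimethyl-1,2,4a,5,6,7,8,8a-octahydronaphthalene-2-carboxylate | C=C[C@@H]1[C@@H](C(=O)OC)C=C[C@@H]2C(C)(C)CCC[C@@]12C | intermediate
20 | methyl 4-hydroxybut-2-ynoate | COC(=O)C#CCO | starting material
21 | methyl (2Z)-4-hydroxy-3-iodobut-2-enoate | COC(=O)/C=C(\I)CO | intermediate
22 | B-alkyl-9-borabicyclo[3.3.1]nonane from 19 (boron on C-12) | C3CCC4CCCC3B4CC[C@@H]1[C@@H](C(=O)OC)C=C[C@@H]2C(C)(C)CCC[C@@]12C | intermediate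
23 | methyl (1R,2S,4aR,8aS)-1-[(3E)-3-(hydroxymethyl)-5-methoxy-5-oxopent-3-en-1-yl]-5,5,8a-trimethyl-1,2,4a,5,6,7,8,8a-octahydronaphthalene-2-carboxylate | COC(=O)/C=C(\CC[C@@H]1[C@@H](C(=O)OC)C=C[C@@H]2C(C)(C)CCC[C@@]12C)CO | intermediate
24 | methyl (1R,2S,4aR,8aS)-1-[(3E)-3-(acetyloxymethyl)-5-methoxy-5-oxopent-3-en-1-yl]-5,5,8a-trimethyl-1,2,4a,5,6,7,8,8a-octahydronaphthalene-2-carboxylate (CNP0190145.1) | COC(=O)/C=C(\CC[C@@H]1[C@@H](C(=O)OC)C=C[C@@H]2C(C)(C)CCC[C@@]12C)COC(C)=O | target

**Step count and risks**

Total step count: 13. Longest linear sequence: 10 steps (1, 2, 3, 4, 7, 8, 9, 10, 12, 13).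

Step 7 (key step). What may go wrong: the catalyst may fail to overrule the facial bias that the neighbouring quaternary C-10 imposes on the enamine (mismatched double stereodifferentiation, eroding C-8), or the Henry closure onto the hindered aldehyde may lag behind side reactions of the open-chain adduct. Fallback: catalyst control is given up for thermodynamic control, and the C7–C8 unit is built on the substrate from two one-carbon partners. Dialdehyde 7 would be condensed at its unhindered aldehyde with methyl glyoxylate 8 (pyrrolidine/benzoic acid, aldol condensation) to the 3-formylacrylate methyl 3-formyl-3-[2-formyl-1,3,3-trimethylcyclohexyl]prop-2-enoate F4. Nitromethane 9 with Et3N or tetramethylguanidine would then add at C-8 (β to the aldehyde) and the nitronate would close ring B by the same Henry reaction, passing through 13 or its epimers. Because the nitro-Michael step, the Henry step and both α-carbonyl centres are reversible under these conditions, the all-equatorial isomer should accumulate. The fallback sets out from 7 and rejoins the route at 14.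

Step 1. What may go wrong: insufficient enantioselectivity, or stalled reductive elimination at the hindered tetrasubstituted enolate. Fallback: the quaternary centre is made by decarboxylative asymmetric allylic alkylation and the allyl group is cut back to vinyl. Ketone 1 would be O-acylated (LiN(SiMe3)2, allyl chloroformate) to allyl 2,6,6-trimethylcyclohex-1-en-1-yl carbonate F1. Pd2(dba)3 with (S)-tert-butyl-PHOX should then give (2S)-2,6,6-trimethyl-2-(prop-2-en-1-yl)cyclohexan-1-one F2. Alkene isomerisation with PdCl2(MeCN)2 would give (2S)-2,6,6-trimethyl-2-[(1E)-prop-1-en-1-yl]cyclohexan-1-one F3, and ethenolysis with the second-generation Hoveyda–Grubbs catalyst under ethylene would give 3. The fallback sets out from 1 and rejoins at 3.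

Step 8. What may go wrong: base-induced loss of nitrous acid towards C-8, or migration of the nitroalkene double bond before the thiol adds. Fallback: the nitroalkene is avoided altogether. The C-6 hydroxyl of 14 would be acylated with phenyl chlorothionoformate and pyridine to the O-phenyl thionocarbonate of 14 F5. Under Barton–McCombie conditions (Bu3SnH, AIBN, toluene, 90 °C) the C-6 radical should expel the nitro group from C-7 by β-scission and give the alkene directly. The fallback sets out from 14 and rejoins at 18, bypassing 17.

**Further compounds**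

F1 | step 1 | allyl 2,6,6-trimethylcyclohex-1-en-1-yl carbonate | C=CCOC(=O)OC1=C(C)CCCC1(C)C
F2 | step 1 | (2S)-2,6,6-trimethyl-2-(prop-2-en-1-yl)cyclohexan-1-one | C=CC[C@]1(C)CCCC(C)(C)C1=O
F3 | step 1 | (2S)-2,6,6-trimethyl-2-[(1E)-prop-1-en-1-yl]cyclohexan-1-one | C/C=C/[C@]1(C)CCCC(C)(C)C1=O
F4 | step 7 | methyl 3-formyl-3-[2-formyl-1,3,3-trimethylcyclohexyl]prop-2-enoate (ring A as in 7, alkene geometry open) | O=CC(=CC(=O)OC)[C@]1(C)CCCC(C)(C)[C@H]1C=O
F5 | step 8 | O-phenyl thionocarbonate of 14 at the C-6 oxygen | O=C[C@@H]1[C@@H](C(=O)OC)[C@H]([N+](=O)[O-])[C@@H](OC(=S)Oc3ccccc3)[C@@H]2C(C)(C)CCC[C@@]12C
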